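in all of them: substrate 0.17 M; time 20 s

| flask | remark | temperature |
|---|---|---|
| dawn | at 115 °C until 6.0 s, from then on at 85 °C |  |
| noon |  | 100 °C |
| summer |  | 115 °C |
| midnight |  | 85 °C |

    2 substrate → open dimer (k1 = 0.10 M⁻¹ s⁻¹, Ea1 = 75.0 kJ mol⁻¹)
    open dimer → ring dimer (k2 = 0.0079 s⁻¹, Ea2 = 107 kJ mol⁻¹)
    single ring ⇌ isomer of the product (K3 = 1.1, k3 = 0.044 s⁻¹, Ea3 = 107 kJ mol⁻¹, ΔH3 = −2.00 kJ mol⁻¹)
    substrate + open dimer → open trimer (k4 = 0.28 M⁻¹ s⁻¹, Ea4 = 78.0 kJ mol⁻¹)
    substrate ⇌ single ring (K5 = 34, k5 = 0.28 s⁻¹, Ea5 = 97.0 kJ mol⁻¹, ΔH5 = −56.0 kJ mol⁻¹)
    (constants at 100 °C)

- a species is counted by the substrate in it: one open dimer or ring dimer counts as two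
- a species is counted by the substrate in it: one open trimer counts as three
- where a step has two of a species, its rate is k times that concentration squared, and two are used at each turn
- all constants are for 100 °C and move with temperature by the activation energies and enthalpies

1. the flask that comes out highest in share of single ring in all that became single ring or open dimer or open trimer or ring dimer or isomer of the product, or "all alike" when all lie within 1.5 percentage points (dawn / noon / summer / midnight / all alike)
2. share of single ring in all that became single ring or open dimer or open trimer or ring dimer or isomer of the product, dawn
3. share of single ring in all that became single ring or open dimer or open trimer or ring dimer or isomer of the product, noon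
4. share of single ring in all that became single ring or open dimer or open trimer or ring dimer or isomer of the product, summer
5. share of single ring in all that became single ring or open dimer or open trimer or ring dimer or isomer of the product, midnight

We begin with a leftover: the single ring standing above its equilibrium level with the isomer of the product. Each ring is born as single ring, so its surplus starts whole. We follow the fraction of the surplus still left, the ring remainder. We estimate it as the exponential of minus the ring clock times the mean age of the rings. The ring clock is the forward plus the back constant of the ring-to-isomer step, and from the relaxation half-life 2.15 s it is 0.322 s⁻¹ in summer.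

Substrate is the limiting reagent, so we keep its ledger in fractions of the charge, with closure taken as one-way.

First entry, substrate left. Arrhenius and van 't Hoff share one temperature term, so the equilibrium constant of closure, 34 at noon, 72.4 at midnight and 16.9 in summer, scales each constant. Closure runs at 0.28 s⁻¹ at noon, 0.0756 s⁻¹ at midnight and 0.937 s⁻¹ in summer. With closure one-way, our estimate of the fraction left is 0.220 at midnight and 0.00370 at noon. Substrate left stays outside the share.

Second entry, chains: open dimer and what grows from it. Their share of the converted substrate is about the dimerisation constant times the charged concentration over the closure constant. That gives 0.0607 at noon and 0.0462 in summer. At midnight, with closure unfinished, we multiply by one plus the fraction left and get 0.0997.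

Third entry, the ring pair takes the rest. Its equilibrium single ring part is one over one plus the constant of the ring-to-isomer step, and the remainder lifts it above that. Mean age is the time minus the mean wait for closure, which is one over the closure constant. At noon that is 16.4 s, so the remainder is 0.252. At midnight the clock is 0.0196 s⁻¹. Unfinished closure adds to the age the time multiplied by the fraction left over the fraction converted, giving 12.4 s and a remainder of 0.784. In summer the remainder is 0.00224. In dawn, the mean wait for closure is shorter than the time of the change, so we use summer's entries and add the exponents of both stretches, which gives 0.155.

The books close. Our shares are 53.7 % for dawn, 57.1 % for noon, 46.1 % for summer and 79.7 % for midnight, which comes out highest.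

The forecast names midnight, with 54.5 %, 57 %, 46 % and 79 % in the same order of flasks. It reasons from “how far single ring has relaxed toward” equilibrium.

The simulation gives midnight as highest, with 54.3 %, 57.4 %, 45.9 % and 80.4 %. Forecast and ledger stand close to these. Our estimate of the summer remainder was 0.00224. Now read the summer flask earlier, at 5.0 s. The ring clock stays 0.322 s⁻¹, the mean age is 3.93 s, and the remainder is 0.281. The ledger then gives 59.9 %. That neighbouring flask gives 60.0 %, with single ring, at 57.4 % of the charge, holding most.

(The rate constants are made up; the result is computed.)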